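Against the eta run your flask is charged with less G, 0.400 M to 0.56 M, and you wanted a quick number for L at 5.0 min, with your hunch that more G pays.

| flask | Q | G | remark | time |
|---|---|---|---|---|
| eta | 0.20 M | 0.56 M | run made earlier |  |
| alpha | 0.20 M | 0.88 M | run made earlier |  |
| epsilon | 0.10 M | 0.40 M | run made earlier |  |
| flask | 0.20 M | 0.400 M |  | 5.0 min |

| run | time / min | L / % | Q / % |
|---|---|---|---|
| eta | 0.833 | 3 | 77 |
| eta | 1.50 | 2 | 68 |
| eta | 2.50 | 5 | 55 |
| eta | 3.00 | 11 | 51 |
| eta | 4.00 | 10 | 42 |
| eta | 5.00 | 12 | 35 |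
| eta | 6.00 | 16 | 29 |
| alpha | 0.500 | 3 | 83 |
| alpha | 0.667 | 3 | 75 |
| alpha | 1.00 | 4 | 66 |
| alpha | 1.50 | 3 | 51 |
| alpha | 2.50 | 12 | 39 |
| alpha | 4.00 | 18 | 26 |
| alpha | 6.00 | 19 | 12 |
| epsilon | 1.33 | 0 | 79 |
| epsilon | 2.50 | 3 | 64 |
| epsilon | 4.00 | 8 | 50 |
| epsilon | 5.00 | 10 | 45 |
| epsilon | 6.00 | 13 | 37 |

(readings scatter by 2 percentage points)



1. equivalents of G to Q, everything else as given, that leave most L at 5.0 min
2. the amount of L then, in percent of the Q charged
3. the amount of L with the amounts as given

I followed one Q molecule: its chance of still being Q was exp(−a), where a, its exposure, is s·[G]·t with [G] as charged. The eta reading of 35% Q at 5.00 min gave s = 0.375 /M/min, the exposure constant, a pseudo-first-order figure on charged G that carries the scatter of that reading.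

For your flask the constant then gave a = 0.750, so Q near 47.2%. The epsilon reading at 5.00 min stood at exposure 0.799 by its Q, with L 10%, and your flask lay just below that, so I expected a little less L.

For the top, the alpha readings showed L 18% at exposure 1.35 and 19% at 2.12. By the constant, reaching the latter in 5.0 min came to 5.65 equivalents with L about 19%, my estimate from scattered readings.

The forecast gave L 8% (5.5% to 10.5%) as charged, and 20% (17% to 24%) at 4.8 equiv (3.8 equiv to 7.5 equiv), fewer equivalents than mine, reasoning that “The curve flattens, so L is probably consumed”.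

The flask gave L 8.58% as charged and a maximum of 20.4% at 5.77 equiv, where Q stood at 11.1%. The exposure constant puts those equivalents at a = 2.16, or Q 11.5%, while the forecast placed its peak near 1.7; that is where the two part.

    Q + G → Z (k = 0.500 /M/min)
    G + Z → L (k = 0.380 /M/min)
    G + L → X (k = 0.600 /M/min)
    G ⇌ J (K = 0.400, k = 0.0550 /min)
    Q + L → E (k = 0.600 /M/min)

For the neighbour flask, your charge but with 0.68 M of G, the constant gave a = 1.27, so Q 28.1%, and L between the eta 12% at exposure 1.05 and the alpha 18%. That flask gave Q 27.6% and L 15.8%.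

The data were computed from invented constants, noise included.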